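**Retrosynthetic overview**
1. The γ-lactone is closed last, as in the biosynthesis: the C12 primary allylic alcohol is oxidised to the aldehyde, trapped by O-8 as the lactol and oxidised on to the lactone.
2. The six-membered carbocycle is closed at C6–C7 by the cyclase-type event of the pathway: an allylic oxocarbenium at C6 is attacked by the C7=C11 olefin and a methyl proton is lost to leave the 2-propenyl unit. C1–C10 is never made, so no fragmentation is needed.
3. The acyclic enal comes from an aldol condensation at C5/C10 between a citronellal-derived enol silane (C1–C6, C4 from (S)-citronellal) and a C7–C14 ketone.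
4. The ketone comes from acetonyl methacrylate and prenal (boron aldol sets C8), then SeO2 oxidation at C12.
5. Ring order: carbocycle first (C8 controls C7 and C6), lactone second.

Assumption: the SMILES is taken literally, i.e. (4S,6S,7S,8R) with H-6/H-7 cis and H-7/H-8 trans (trans-fused lactone); atoms are numbered C1–C15 as in 1,10-seco-eudesmanes (C1 = CH2OAc end, C4 = side-chain stereocentre, C5=C10 ring olefin, C6 = CHOAc, C7/C8 = lactone fusion, C14 = CH2O-methacrylate).

**Route**

Step 1
Reactants: 1 (S)-citronellal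
Product: 2 (6S)-8,8-dimethoxy-2,6-dimethyloct-2-ene
Conditions: HC(OMe)3, MeOH, pyridinium p-toluenesulfonate (cat.), rt
Reagents that add atoms: trimethyl orthoformate, COC(OC)OC; methanol, CO
Why: Acid-catalysed acetalisation (orthoformate as water scavenger) masks the aldehyde so that only the C1 end is touched in step 2; the C4 stereocentre comes from 1 and is not involved.

Step 2
Reactants: 2 (6S)-8,8-dimethoxy-2,6-dimethyloct-2-ene
Product: 4 (3S)-6-hydroxy-3-methylhexanal, via hydroxy acetal 3 (not isolated)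
Conditions: O3, CH2Cl2/MeOH, −78 °C; NaBH4, −78 °C → rt; then 1 M HCl, THF/H2O, rt
Reagents that add atoms: ozone, [O-][O+]=O; water, O
Why: Ozonolysis of the isopropylidene with reductive work-up gives the C1 primary alcohol, and the acidic quench hydrolyses the acetal back to the aldehyde.

Step 3
Reactants: 4 (3S)-6-hydroxy-3-methylhexanal
Product: 5 (3S)-3-methyl-1,6-bis(trimethylsilyloxy)hex-1-ene (E/Z mixture)
Conditions: TMSCl, Et3N, DMF, 80 °C
Reagents that add atoms: chlorotrimethylsilane, C[Si](C)(C)Cl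
Why: Silyl enol ether formation under House conditions turns C5 into the nucleophile for step 8 and caps O-1 as a labile TMS ether.

Step 4
Reactants: 6 chloroacetone; 7 methacrylic acid
Product: 8 2-oxopropyl methacrylate
Conditions: K2CO3, KI (cat.), 2,6-di-tert-butyl-4-methylphenol (cat.), acetone, 50 °C
Reagents that add atoms: none
Why: SN2 O-alkylation of the carboxylate by the activated α-chloro ketone puts the C14 methacrylate in place from the start.

Step 5
Reactants: 8 2-oxopropyl methacrylate; 9 prenal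
Product: 11 (4R)-4-hydroxy-6-methyl-2-oxohept-5-en-1-yl methacrylate, via boron enolate 10 (not isolated)
Conditions: (−)-Ipc2BCl, Et3N, Et2O, 0 °C; then 9, −78 → −20 °C; H2O2, MeOH/pH 7 buffer, 0 °C
Reagents that add atoms: none
Why: Paterson boron aldol, in which the bulky borane is expected to enolise the methyl group and the enol borinate adds to the Re face of prenal through the boat transition state typical of methyl-ketone borinates, setting C8 as (R) (about 80% ee expected; the minor enantiomer becomes a separable diastereomer after step 8).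

Step 6
Reactants: 11 (4R)-4-hydroxy-6-methyl-2-oxohept-5-en-1-yl methacrylate
Product: 12 (4R,5E)-4,7-dihydroxy-6-methyl-2-oxohept-5-en-1-yl methacrylate
Conditions: SeO2 (0.5 equiv), t-BuOOH, salicylic acid (cat.), CH2Cl2, rt
Reagents that add atoms: tert-butyl hydroperoxide, CC(C)(C)OO; selenium dioxide, O=[Se]=O
Why: SeO2 allylic oxidation (ene reaction then [2,3]-shift) oxidises the methyl trans to the chain at the more substituted olefin carbon, which gives the C12 oxygen and leaves the methyl (C13) cis to C8 as step 9 needs.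

Step 7
Reactants: 12 (4R,5E)-4,7-dihydroxy-6-methyl-2-oxohept-5-en-1-yl methacrylate
Product: 13 (4R,5E)-4,7-bis(tert-butyldimethylsilyloxy)-6-methyl-2-oxohept-5-en-1-yl methacrylate
Conditions: TBSCl, imidazole, DMF, 0 °C → rt
Reagents that add atoms: tert-butyldimethylsilyl chloride, CC(C)(C)[Si](C)(C)Cl
Why: Silylation of both hydroxyls stops O-8 from forming a lactol with C6 later and keeps O-8 and O-12 apart from the oxygens that will be acetylated.

Step 8
Reactants: 5 (3S)-3-methyl-1,6-bis(trimethylsilyloxy)hex-1-ene; 13 (4R,5E)-4,7-bis(tert-butyldimethylsilyloxy)-6-methyl-2-oxohept-5-en-1-yl methacrylate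
Product: 15 (5R,6E)-5,8-bis(tert-butyldimethylsilyloxy)-2-[(2S)-5-hydroxypentan-2-yl]-3-[(methacryloyloxy)methyl]-7-methylocta-2,6-dienal (2E/2Z mixture), via aldol adduct 14 (not isolated)
Conditions: TiCl4, CH2Cl2, −78 °C; aq. NaHCO3; crude: pyridinium p-toluenesulfonate (cat.), benzene, 50 °C; then citric acid, MeOH, 0 °C
Reagents that add atoms: none
Why: Mukaiyama aldol of the aldehyde enol silane with the TiCl4-activated α-acyloxy ketone forms C5–C10, acid-catalysed dehydration of the tertiary aldol gives the conjugated tetrasubstituted enal (geometry uncontrolled, about 1:1), and the mild acid removes only the TMS ether; C4 and C8 are not touched.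

Step 9
Reactants: 15 the enal (2E/2Z mixture)
Product: 17 {(3S,4R,5R)-3-acetoxy-2-[(2S)-5-acetoxypentan-2-yl]-5-(tert-butyldimethylsilyloxy)-4-[3-(tert-butyldimethylsilyloxy)prop-1-en-2-yl]cyclohex-1-en-1-yl}methyl methacrylate, via ene diol 16 (not isolated)
Conditions: Me2AlCl (3 equiv), CH2Cl2, −78 → 0 °C; then pyridine, Ac2O, 4-(dimethylamino)pyridine, 0 °C → rt
Reagents that add atoms: acetic anhydride, CC(=O)OC(C)=O
Why: Proposed new method: a Me2AlCl-promoted type 1 carbonyl-ene (Prins-type) closure of a tetrasubstituted enal run under E/Z-equilibrating conditions, in which the Lewis-acid-bound enal is a 1-oxyallyl cation whose C5–C10 bond can rotate (also through reversible chloride conjugate addition) so that both isomers drain through the (2E)-form, the only one whose CHO reaches C7; C7 attacks anti to the C8 silyloxy group (C8–H eclipses the olefin to avoid A(1,3) strain with the cis methyl, giving 7,8-trans), the C6–O bond goes pseudoaxial to avoid A(1,2) strain with the branched C5 substituent (giving 6,7-cis), the cis methyl C13 gives its hydrogen to oxygen to leave the 2-propenyl unit, and both aluminium alkoxides (O-6 and O-1) are acetylated in the same flask; the closest known reactions are the Lewis-acid carbonyl-ene cyclisations of citronellal to isopulegol and of neral to isopiperitenol and the in situ acetylation of aluminium alkoxides.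

Step 10
Reactants: 17 the bis-silyl diacetate
Product: 18 {(3S,4S,5R)-3-acetoxy-2-[(2S)-5-acetoxypentan-2-yl]-5-hydroxy-4-(3-hydroxyprop-1-en-2-yl)cyclohex-1-en-1-yl}methyl methacrylate
Conditions: HF·pyridine, pyridine/THF, 0 °C → rt
Reagents that add atoms: none
Why: Buffered fluoride cleaves both TBS ethers and leaves the three esters and all stereocentres as they are (the C7 label changes from R to S only because the CIP priorities change).

Step 11
Reactants: 18 the diol diacetate
Product: 21 [(3aS,4S,7aR)-4-acetoxy-5-[(2S)-5-acetoxypentan-2-yl]-3-methylidene-2-oxo-2,3,3a,4,7,7a-hexahydro-1-benzofuran-6-yl]methyl methacrylate (target), via hydroxy enal 19 (not isolated), via lactol 20 (not isolated)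
Conditions: TEMPO (2,2,6,6-tetramethylpiperidin-1-oxyl, cat.), PhI(OAc)2, CH2Cl2, rt
Reagents that add atoms: none
Why: Oxidative lactonisation, in which TEMPO/PhI(OAc)2 oxidises only the primary allylic alcohol, the aldehyde is trapped by the trans C8 hydroxyl as the lactol and this is oxidised to the α-methylene-γ-lactone; O-6 is blocked as acetate and no stereocentre changes.

**Compound list**
1 | (S)-citronellal, (3S)-3,7-dimethyloct-6-enal | C[C@@H](CCC=C(C)C)CC=O | starting material
2 | (6S)-8,8-dimethoxy-2,6-dimethyloct-2-ene | C[C@@H](CCC=C(C)C)CC(OC)OC | intermediate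
3 | (4S)-6,6-dimethoxy-4-methylhexan-1-ol | C[C@@H](CCCO)CC(OC)OC | intermediate
4 | (3S)-6-hydroxy-3-methylhexanal | C[C@@H](CCCO)CC=O | intermediate
5 | (3S)-3-methyl-1,6-bis(trimethylsilyloxy)hex-1-ene, E/Z mixture | C[C@@H](CCCO[Si](C)(C)C)C=CO[Si](C)(C)C | intermediate
6 | chloroacetone | CC(=O)CCl | starting material
7 | methacrylic acid | C=C(C)C(=O)O | starting material
8 | 2-oxopropyl methacrylate | CC(=O)COC(=O)C(C)=C | intermediate
9 | prenal, 3-methylbut-2-enal | CC(C)=CC=O | starting material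
10 | 2-[(diisopinocampheylboryl)oxy]prop-2-en-1-yl methacrylate (Ipc groups from (+)-α-pinene) | C=C(C)C(=O)OCC(=C)OB([C@@H]1C[C@@H]2C[C@H]([C@H]1C)C2(C)C)[C@@H]1C[C@@H]2C[C@H]([C@H]1C)C2(C)C | intermediate
11 | (4R)-4-hydroxy-6-methyl-2-oxohept-5-en-1-yl methacrylate | C=C(C)C(=O)OCC(=O)C[C@@H](O)C=C(C)C | intermediate
12 | (4R,5E)-4,7-dihydroxy-6-methyl-2-oxohept-5-en-1-yl methacrylate | C=C(C)C(=O)OCC(=O)C[C@@H](O)/C=C(C)/CO | intermediate
13 | (4R,5E)-4,7-bis(tert-butyldimethylsilyloxy)-6-methyl-2-oxohept-5-en-1-yl methacrylate | C=C(C)C(=O)OCC(=O)C[C@@H](O[Si](C)(C)C(C)(C)C)/C=C(C)/CO[Si](C)(C)C(C)(C)C | intermediate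
14 | (5R,6E)-5,8-bis(tert-butyldimethylsilyloxy)-3-hydroxy-3-[(methacryloyloxy)methyl]-7-methyl-2-[(2S)-5-(trimethylsilyloxy)pentan-2-yl]oct-6-enal, C2/C3 epimers, formed as its titanium alkoxide | O=CC([C@@H](C)CCCO[Si](C)(C)C)C(O)(COC(=O)C(C)=C)C[C@@H](O[Si](C)(C)C(C)(C)C)/C=C(C)/CO[Si](C)(C)C(C)(C)C | intermediate
15 | (5R,6E)-5,8-bis(tert-butyldimethylsilyloxy)-2-[(2S)-5-hydroxypentan-2-yl]-3-[(methacryloyloxy)methyl]-7-methylocta-2,6-dienal, 2E/2Z mixture | O=CC([C@@H](C)CCCO)=C(COC(=O)C(C)=C)C[C@@H](O[Si](C)(C)C(C)(C)C)/C=C(C)/CO[Si](C)(C)C(C)(C)C | intermediate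
16 | {(3S,4R,5R)-5-(tert-butyldimethylsilyloxy)-4-[3-(tert-butyldimethylsilyloxy)prop-1-en-2-yl]-3-hydroxy-2-[(2S)-5-hydroxypentan-2-yl]cyclohex-1-en-1-yl}methyl methacrylate, formed as its aluminium alkoxide | C=C(C)C(=O)OCC1=C([C@@H](C)CCCO)[C@@H](O)[C@@H](C(=C)CO[Si](C)(C)C(C)(C)C)[C@H](O[Si](C)(C)C(C)(C)C)C1 | intermediate
17 | {(3S,4R,5R)-3-acetoxy-2-[(2S)-5-acetoxypentan-2-yl]-5-(tert-butyldimethylsilyloxy)-4-[3-(tert-butyldimethylsilyloxy)prop-1-en-2-yl]cyclohex-1-en-1-yl}methyl methacrylate | C=C(C)C(=O)OCC1=C([C@@H](C)CCCOC(C)=O)[C@@H](OC(C)=O)[C@@H](C(=C)CO[Si](C)(C)C(C)(C)C)[C@H](O[Si](C)(C)C(C)(C)C)C1 | intermediate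
18 | {(3S,4S,5R)-3-acetoxy-2-[(2S)-5-acetoxypentan-2-yl]-5-hydroxy-4-(3-hydroxyprop-1-en-2-yl)cyclohex-1-en-1-yl}methyl methacrylate | C=C(C)C(=O)OCC1=C([C@@H](C)CCCOC(C)=O)[C@@H](OC(C)=O)[C@@H](C(=C)CO)[C@H](O)C1 | intermediate
19 | {(3S,4S,5R)-3-acetoxy-2-[(2S)-5-acetoxypentan-2-yl]-5-hydroxy-4-(3-oxoprop-1-en-2-yl)cyclohex-1-en-1-yl}methyl methacrylate | C=C(C)C(=O)OCC1=C([C@@H](C)CCCOC(C)=O)[C@@H](OC(C)=O)[C@@H](C(=C)C=O)[C@H](O)C1 | intermediate
20 | [(3aS,4S,7aR)-4-acetoxy-5-[(2S)-5-acetoxypentan-2-yl]-2-hydroxy-3-methylidene-2,3,3a,4,7,7a-hexahydro-1-benzofuran-6-yl]methyl methacrylate, C2 epimers | C=C(C)C(=O)OCC1=C([C@@H](C)CCCOC(C)=O)[C@@H](OC(C)=O)[C@H]2C(=C)C(O)O[C@@H]2C1 | intermediate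
21 | [(3aS,4S,7aR)-4-acetoxy-5-[(2S)-5-acetoxypentan-2-yl]-3-methylidene-2-oxo-2,3,3a,4,7,7a-hexahydro-1-benzofuran-6-yl]methyl methacrylate | C=C(C)C(=O)OCC1=C([C@@H](C)CCCOC(C)=O)[C@@H](OC(C)=O)[C@H]2C(=C)C(=O)O[C@@H]2C1 | target

**Step count**
Total steps: 11. Longest linear sequence: 8 (steps 4 to 11, from chloroacetone).

**Three steps most likely to fail**

Step 9 (ene closure). The risks are that the (2Z)-enal does not equilibrate, that the hindered enal is too poor an enophile, or that C6 comes out trans to C7. The fallback sets out from aldol adduct 14, isolated from step 8 by stopping after the bicarbonate work-up, and comes back at 16. With Me2AlCl at −78 °C the saturated aldehyde of 14 undergoes the same C6–C7 carbonyl-ene closure with no olefin-geometry requirement and gives the cyclohexane-1,3-diol F1. Dess–Martin periodinane oxidises only its secondary C6 carbinol to the β-hydroxy ketone F2. Martin sulfurane removes the tertiary C10 hydroxyl toward C5 to give the cyclohexenone F3. Reagent-controlled 1,2-reduction with (R)-1-methyl-3,3-diphenyltetrahydro-1H,3H-pyrrolo[1,2-c][1,3,2]oxazaborole and catecholborane, followed by citric acid in MeOH to remove the TMS ether, gives 16, which is acetylated to 17 as in step 9.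

Step 8 (aldol condensation to the tetrasubstituted enal). The risk is that the branched enol silane does not add to the hindered ketone. The fallback sets out from 4 and comes back at 15. Compound 4 is silylated at O-1 and condensed with tert-butylamine to the N-tert-butyl aldimine F4. Deprotonation with LiN(iPr)2 and transmetalation with anhydrous CeCl3 at −78 °C gives an aza-enolate that adds to ketone 13 to form the β-hydroxy imine F5. Aqueous oxalic acid hydrolyses the imine, removes the TMS ether and dehydrates the aldol to 15.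

Step 5 (boron aldol). The risks are enolisation on the acyloxymethyl side and modest enantioselectivity. The fallback sets out from 9 and comes back at 11. A Ti(OiPr)4/1,1'-bi-2-naphthol-catalysed Mukaiyama aldol of 1-(tert-butylsulfanyl)-1-(trimethylsilyloxy)ethene with 9 (using the binaphthol antipode that gives the R carbinol) gives the β-hydroxy thioester F6. MeNH(OMe)·HCl with i-PrMgCl converts it to the Weinreb amide F7. LiCH2Cl, made from ICH2Cl and MeLi·LiBr at −78 °C, gives the chloromethyl ketone F8. Displacement of chloride with potassium methacrylate (from 7 and K2CO3) gives 11 with no regiochemical ambiguity.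

Further compounds
F1 | step 9 | {1,3-dihydroxy-5-(tert-butyldimethylsilyloxy)-4-[3-(tert-butyldimethylsilyloxy)prop-1-en-2-yl]-2-[(2S)-5-(trimethylsilyloxy)pentan-2-yl]cyclohexyl}methyl methacrylate (4,5-trans; C1/C2/C3 mixture) | C=C(C)C(=O)OCC1(O)C([C@@H](C)CCCO[Si](C)(C)C)C(O)[C@@H](C(=C)CO[Si](C)(C)C(C)(C)C)[C@H](O[Si](C)(C)C(C)(C)C)C1
F2 | step 9 | {1-hydroxy-3-oxo-5-(tert-butyldimethylsilyloxy)-4-[3-(tert-butyldimethylsilyloxy)prop-1-en-2-yl]-2-[(2S)-5-(trimethylsilyloxy)pentan-2-yl]cyclohexyl}methyl methacrylate (4,5-trans; C1/C2 mixture) | C=C(C)C(=O)OCC1(O)C([C@@H](C)CCCO[Si](C)(C)C)C(=O)[C@@H](C(=C)CO[Si](C)(C)C(C)(C)C)[C@H](O[Si](C)(C)C(C)(C)C)C1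
F3 | step 9 | {(4S,5R)-3-oxo-5-(tert-butyldimethylsilyloxy)-4-[3-(tert-butyldimethylsilyloxy)prop-1-en-2-yl]-2-[(2S)-5-(trimethylsilyloxy)pentan-2-yl]cyclohex-1-en-1-yl}methyl methacrylate | C=C(C)C(=O)OCC1=C([C@@H](C)CCCO[Si](C)(C)C)C(=O)[C@@H](C(=C)CO[Si](C)(C)C(C)(C)C)[C@H](O[Si](C)(C)C(C)(C)C)C1
F4 | step 8 | (3S)-N-tert-butyl-3-methyl-6-(trimethylsilyloxy)hexan-1-imine | CC(C)(C)N=CC[C@@H](C)CCCO[Si](C)(C)C
F5 | step 8 | (5R,6E)-5,8-bis(tert-butyldimethylsilyloxy)-1-(tert-butylimino)-3-hydroxy-3-[(methacryloyloxy)methyl]-7-methyl-2-[(2S)-5-(trimethylsilyloxy)pentan-2-yl]oct-6-ene (C2/C3 epimers) | CC(C)(C)N=CC([C@@H](C)CCCO[Si](C)(C)C)C(O)(COC(=O)C(C)=C)C[C@@H](O[Si](C)(C)C(C)(C)C)/C=C(C)/CO[Si](C)(C)C(C)(C)C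
F6 | step 5 | S-tert-butyl (3R)-3-hydroxy-5-methylhex-4-enethioate | CC(C)=C[C@H](O)CC(=O)SC(C)(C)C
F7 | step 5 | (3R)-3-hydroxy-N-methoxy-N,5-dimethylhex-4-enamide | CC(C)=C[C@H](O)CC(=O)N(C)OC
F8 | step 5 | (4R)-1-chloro-4-hydroxy-6-methylhept-5-en-2-one | CC(C)=C[C@H](O)CC(=O)CCl
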